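All runs are simulated from invented constants.

At early times the east flask has 30.2 % of the substrate charged as target after 20.0 h. Dividing by the substrate present, I read an apparent first-order constant of 0.0180 /h for that stretch.

- east: substrate 0.050 M; enzyme 0.037 mol%; the very flask that is asked about, followed so far
- flask: substrate 0.050 M; enzyme 0.037 mol%; time 8.0 d

east run (percent of the substrate charged)

| time / h | target / % |
|---|---|
| 20.0 | 30.2 |
| 40.0 | 48.2 |
| 72.0 | 59.2 |
| 96.0 | 65.2 |
| 120 | 65.8 |
| 144 | 67.9 |

(readings scatter by 1 percentage point)

- delta: change nothing and wait 2.5 d more
- gamma: at 8.0 d take out 90 % of the target then present, then wait 2.5 d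
- eta: at 8.0 d add enzyme, 100 % of the amount charged, then wait 2.5 d
- alpha: at 8.0 d add substrate, 50.0 % of the amount charged, then wait 2.5 d

- target taken out counts as made
- the analysis behind the earlier runs scatters by 1 percentage point, standard deviation
- additions bring no volume worth counting

- target, in percent of the substrate first charged, at 8.0 d
- the remedy with the largest gain of target, or "none" below 2 percentage points (delta / gamma / eta / alpha / none)
- target present, with what was taken out counted in, in percent of the substrate first charged, after eta
- target present, with what was taken out counted in, in percent of the substrate first charged, after alpha

If that constant held, 3.16 % of the substrate would be left at 8.0 d. The readings refuse this: between 96.0 h and 144 h I read a constant of 0.00168 /h, far less than the early one, a ratio of 0.0933. Substrate is already divided out, so I suspect the concentration of working enzyme, charged at 0.037 mol%.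

Running the late constant on from the last reading, I reckon 70.4 % at 8.0 d. But that constant rests on a rise of 2.7 percentage points against a scatter of 1 point, so it is rough. The objection shrinks, though, since the whole extrapolated gain is 2.5 points.

For the remedies I carry the reach, the natural logarithm of substrate charged over substrate left. It stands at 1.14 after 144 h, and I take it to grow with the enzyme charge. A fresh charge should then repeat the early reach, leaving the share the first charge left at 72.0 h; that is the nearest reading, but it stands later than the end of the wait of 2.5 d, so my figure for eta leans high. That makes eta about 87.9 %, while alpha, on the late constant, gives about 78.0 %.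

The honest objection is an equilibrium near the late readings, under which fresh enzyme adds no reach and added substrate is the remedy that gains. I cannot compute that away from these readings, so eta is my judgement.

The forecast differs: 69.5 % (68 % to 71 %), best alpha, eta 71 % (69 % to 88 %), alpha 96 % (71 % to 100 %). Its ground: “I lean slightly to equilibrium because the first-order approach is simple and the plateau is clean.”

The flask gives 72.2 % at 8.0 d, and the best remedy is eta, with 90.7 % after eta against 81.3 % after alpha.

    substrate + enzyme ⇌ complex (K = 55.0 /M, k = 213 /M/min)
    complex → enzyme + target (k = 1.40 /min)
    2 enzyme → spent catalyst (k = 5.39 /M/min)
    enzyme ⇌ dormant form (K = 21.9, k = 0.00107 /min)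

At 192 h the dormant form holds 89.2 % of the catalyst charged. The reach of the flask is 1.28 at 192 h, against the 1.14 I read at 144 h. A neighbour flask charged with 0.013 M of substrate at the same loading has its enzyme charge lowered in the ratio of 0.013 M to 0.050 M, so its reach scales to 0.333, which leaves 71.7 % of the substrate, and that neighbour holds 70.3 % at 192 h.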